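## The problem

Atom labels used throughout, for every bicyclic compound: C1 allyl bridgehead, C2=C3 (C3 carries OMe), C4, C5 oxygenated bridgehead, C6 aryl carbon, C7 methyl carbon, C8 one-carbon bridge.

The target is (1R,4S,5R,6S,7R)-4-hydroxy-6-(4-hydroxy-3-methoxyphenyl)-3,5-dimethoxy-7-methyl-1-(prop-2-en-1-yl)bicyclo[3.2.1]oct-2-en-8-one. A six-membered ring (C1–C2–C3–C4–C5–C8) and a cyclopentanone (C1–C8–C5–C6–C7) share the C1–C8–C5 unit, and both bridgeheads are fully substituted (C1 all-carbon, C5 a tertiary ether). There are five stereocentres. The two bridgeheads fix each other. The aryl group on C6 is endo (towards the C2–C4 bridge) and the methyl group on C7 is exo, so the two are trans. The C4 hydroxyl lies on the face turned towards the C6–C7 bridge.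

The trans C6/C7 relation can be taken from an (E)-alkene, but the endo orientation has to come from the ring-forming event. Once the bicycle stands, the endo aryl group covers one face of C4, so C4 can be set last by the substrate. Nothing in the molecule sets the absolute configuration, so a resolution or an asymmetric step is needed.

Sensitive groups:
- the C2=C3 enol ether beside an allylic carbinol (acid);
- the C4–OH/C8=O β-hydroxy ketone (retro-aldol in base);
- the terminal allyl group (no hydrogenation, no isomerising metals);
- the free phenol (oxidation).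

The enabling feature is that C5 carries oxygen and sits between the C8 carbonyl and the oxygenated C4. At the C4-ketone level, O–C5–C4=O is an α-ketol. Its C5–C6 bond can therefore arise by a 1,2-shift of C6 from C4 to C5 in the isomeric ketol (hydroxyl on C4, carbonyl on C5), which is a bicyclo[2.2.2]octenone and hence a Diels–Alder adduct.

## Retrosynthesis

**14 to 12.** No skeletal bond is cut. The phenol is traced to its triisopropylsilyl ether 13 and the C4 carbinol to the ketone of dione 12. C4 must in any case pass through the ketone level for the ketol logic, and the endo aryl group should direct hydride to the correct face. The forward step must reduce the C4 enone carbonyl and leave the C8 carbonyl.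

**12 to 10.** The C8 carbonyl is masked as the dimethyl ketal and the C5 methyl ether is cut at O–CH3, giving tertiary alcohol 10 by way of 11. The ketal is the form in which C8 arrives from the dearomatisation, and the free C5 hydroxyl is what the ketol shift delivers. The forward sequence needs a methylation that generates no alkoxide, then acid hydrolysis while the enol ether is still protected by conjugation with the C4 carbonyl.

**10 to 9 (key disconnection).** The C5–C6 bond is cut and C6 is reconnected to C4. This turns the bicyclo[3.2.1]octenone into the bridgehead-hydroxy bicyclo[2.2.2]octenone 9. Cutting C1–C7 or C1–C2 instead would leave a quaternary centre to be made by alkylation of a hindered cyclopentanone. The C5–C6 cut exposes a cyclohexene with a two-carbon bridge, a Diels–Alder retron. The forward reaction must move C6 and not the vinylic C3.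

**9 to 7.** The bridgehead hydroxyl is traced to an acetate (8), and 8 to the racemate 7 by resolution. The acetate is needed earlier as the group that steers the dearomatisation and activates the diene.

**7 to 6 + 5.** The C4–C6 and C1–C7 bonds are cut. The partners are the masked ortho-quinone 6 and the silyl ether 5 of (E)-isoeugenol. This one cut removes both quaternary bridgeheads and the C6/C7 pair. The forward cycloaddition must be regioselective (benzylic carbon to C4) and endo.

**6 to 1, 5 to 4.** Dienone 6 is the oxidative dearomatisation product of phenol 3 in methanol. Phenol 3 is the monoacetate of catechol 2, which is apiole 1 without its methylene acetal; apiole already has the allyl group and all four ring oxygens in place. Silyl ether 5 comes from (E)-isoeugenol 4.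

## Roads not taken

**Alternative 1:** The C1–C2 bond is cut, so the six-membered ring is closed last on a finished cyclopentane. The forward key step is anodic oxidation (carbon anode, LiClO4, methanol, 2,6-lutidine) giving ketone A1 from the C8 silyl enol ether A2. The radical cation is attacked at C1 by the terminal carbon of the α-methoxyvinyl group, and the C3 oxocarbenium ion takes up methanol.
- Merits: two nucleophilic carbons are joined to make the quaternary C1; the ring can only close cis-bridged; the C4 carbinol is already present and protected, so no late selective reduction is needed; the absolute configuration could be set while A2 is made, without a resolution. In these two respects this road is better than the chosen one.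
- Weak points: A2 must already contain C4, C5 (a quaternary ether), C6 and C7, none of which the key step sets. The electron-rich arene, the allyl alkene and methanol capture at C1 compete for the radical cation. A1 holds C3 as a ketal, so methanol must later be eliminated towards C2 and not C4.
- Comparison: the chosen plan sets against this two commercial building blocks, both bridgeheads and the C6/C7 pair from one cycloaddition, and an enol ether that is in place from the start.

**Alternative 2:** The C6–C7 bond of the cyclopentane is cut, leading to the acyclic dienone A4. The forward key step is a reductive Nazarov cyclisation: Et3SiOTf activation, conrotatory 4π closure, and Et3SiH capture of the oxyallyl cation at C5, giving silyl enol ether A3.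
- Merits: orbital symmetry guarantees the trans aryl/methyl relation, which is firmer than the endo preference the chosen plan relies on. A4 is made by simple carbonyl chemistry.
- Weak points: only the cyclopentane is built. C5 emerges as CH(OMe) and must still become quaternary, so the centre set by hydride is lost again. The C1–C2 and C4–C5 bonds and the whole three-carbon bridge remain, which calls for a second, unsolved bridging annulation. The site of hydride capture (C5 or C1) is uncertain, and the product is racemic.
- Comparison: the chosen plan is weaker on C6/C7 control but reaches the complete carbon skeleton in two C–C bond-forming steps.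

**Alternative 3:** The C1–C2 and C2–C3 bonds are cut and C2 is excised as a one-carbon unit, leaving cyclopentanone A6 with a methoxyacetyl group on C5. In the forward key step DMF dimethyl acetal condenses at the C3 methylene to give enaminone A7. Acid then lets the C1 enol add to the aminomethylene carbon with loss of dimethylamine, giving dione A5.
- Merits: A5 is the tert-butyldimethylsilyl analogue of 12, reached without methylating a tertiary alcohol and without ketal hydrolysis. This end game is shorter than the chosen one.
- Weak points: A6 is a non-enolisable 1,3-diketone at a quaternary carbon, open to retro-Claisen cleavage by the amine and methanol released. The closure asks a hindered tertiary enol carbon to attack a weakly electrophilic vinylogous amide and form a bridgehead quaternary centre. Making A6, with three contiguous stereocentres including quaternary C5, is most of the problem. The C4 reduction issue at the end is the same.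
- Comparison: the chosen plan has the longer end game but sets its stereocentres in one cycloaddition, and forms the critical bond by an intramolecular shift whose geometry is fixed by the bicycle.

Key step: step 7

## Route

Assumption: (E)-isoeugenol is used as the pure (E)-isomer, and the enantiomer of 7 carried on as 8 is identified by anomalous-dispersion X-ray analysis before scale-up.

Step 1
Reactants: 1 apiole (4,7-dimethoxy-5-(prop-2-en-1-yl)-1,3-benzodioxole)
Product: 2 3,6-dimethoxy-4-(prop-2-en-1-yl)benzene-1,2-diol
Conditions: BCl3 (1.2 equiv), CH2Cl2, −78 to −10 °C; then MeOH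
Reagents that add atoms: none
Why: Lewis-acid cleavage of an aryl methylenedioxy acetal: boron binds a dioxole oxygen and chloride opens the O–CH2–O carbon, which is attacked more readily than a methyl ether carbon, so with a slight excess of BCl3 at low temperature the methoxy groups and the allyl group should remain; methanolysis of the boron and chloromethyl intermediates frees the catechol.

Step 2
Reactants: 2 3,6-dimethoxy-4-(prop-2-en-1-yl)benzene-1,2-diol
Product: 3 2-hydroxy-3,6-dimethoxy-4-(prop-2-en-1-yl)phenyl acetate
Conditions: Ac2O (1.0 equiv), Et3N, DMAP (cat.), CH2Cl2, −20 °C to rt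
Reagents that add atoms: acetic anhydride, CC(=O)OC(C)=O
Why: Phenol acylation under conditions in which the two monoacetates interconvert by acyl migration between the vicinal oxygens; the acetate should settle on the oxygen beside the unhindered C6 methoxy group, whose phenol is also the weaker acid, leaving free the hydroxyl beside the buttressed C3 methoxy group as step 4 requires. A minor regioisomer is removable by chromatography and can be re-equilibrated.

Step 3
Reactants: 4 (E)-isoeugenol (2-methoxy-4-[(1E)-prop-1-en-1-yl]phenol)
Product: 5 triisopropyl{2-methoxy-4-[(1E)-prop-1-en-1-yl]phenoxy}silane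
Conditions: TIPSCl, imidazole, DMF, rt
Reagents that add atoms: chlorotriisopropylsilane, CC(C)[Si](Cl)(C(C)C)C(C)C
Why: Silylation of a phenol; the triisopropylsilyl ether keeps the styrene electron-rich, shields the phenol from the oxidant, and should survive the methanolysis of step 6, the aluminium alkoxide and aqueous acid.

Step 4
Reactants: 3 2-hydroxy-3,6-dimethoxy-4-(prop-2-en-1-yl)phenyl acetate; 5 triisopropyl{2-methoxy-4-[(1E)-prop-1-en-1-yl]phenoxy}silane
Product: 7 racemic 4-acetoxy-1-allyl-3,8,8-trimethoxy-7-methyl-6-[3-methoxy-4-(triisopropylsilyloxy)phenyl]bicyclo[2.2.2]oct-2-en-5-one (aryl on C6 syn to C2=C3; methyl on C7 syn to the C5–C8 bridge), via masked ortho-quinone 6 (not isolated)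
Conditions: PhI(OAc)2 (1.05 equiv), MeOH, 0 °C; solvent exchange to toluene; 5 (3 equiv), 80 °C
Reagents that add atoms: methanol, CO
Why: Hypervalent-iodine oxidative dearomatisation in methanol gives the ortho-quinone monoketal 6, methanol entering at the methoxy-bearing ortho carbon because the acetoxy-bearing one is deactivated; 6 then undergoes an inverse-electron-demand Diels–Alder reaction in which the nucleophilic methyl-bearing carbon of 5 bonds to the dienone δ-carbon (C1) and the benzylic carbon to the α-carbon (C4). The endo transition state places the aryl group syn to the new C2=C3 bridge and the (E)-geometry places the methyl group trans to it; the two faces of planar 6 are equivalent, so 7 is racemic.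

Step 5
Reactants: 7 racemic cycloadduct
Product: 8 4-acetoxy-1-allyl-3,8,8-trimethoxy-7-methyl-6-[3-methoxy-4-(triisopropylsilyloxy)phenyl]bicyclo[2.2.2]oct-2-en-5-one, single enantiomer (the one that leads to (1R,4S,5R,6S,7R)-14; configuration as in the SMILES)
Conditions: preparative supercritical-fluid chromatography, amylose tris(3,5-dimethylphenylcarbamate) phase, CO2/2-propanol
Reagents that add atoms: none
Why: Enantiomer separation by chromatography on a chiral stationary phase; no bond is changed, and resolving early keeps the unwanted enantiomer out of all later steps.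

Step 6
Reactants: 8 enantiopure bridgehead acetate
Product: 9 1-allyl-4-hydroxy-3,8,8-trimethoxy-7-methyl-6-[3-methoxy-4-(triisopropylsilyloxy)phenyl]bicyclo[2.2.2]oct-2-en-5-one (stereochemistry as in 8)
Conditions: K2CO3 (0.3 equiv), MeOH, 0 °C; NH4Cl quench
Reagents that add atoms: none
Why: Base-catalysed transesterification (methanolysis) of the acetate, fast because the leaving alkoxide is α to a ketone; substoichiometric carbonate at 0 °C keeps the alkoxide concentration low, so the aryl triisopropylsilyl ether should survive and the ketol shift is left for step 7.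

Step 7
Reactants: 9 bridgehead-hydroxy bicyclo[2.2.2]oct-2-en-5-one
Product: 10 1-allyl-5-hydroxy-3,8,8-trimethoxy-7-methyl-6-[3-methoxy-4-(triisopropylsilyloxy)phenyl]bicyclo[3.2.1]oct-2-en-4-one (aryl endo, methyl exo)
Conditions: Al(OtBu)3 (1.5 equiv), toluene, 90 °C; aqueous potassium sodium tartrate work-up
Reagents that add atoms: none
Why: Ligand exchange gives the aluminium alkoxide of the C4 hydroxyl, and because the bicycle holds the C4–O and C5=O bonds syn-coplanar the metal chelates and activates the ketone. The C4–C6 bond lies nearly parallel to the carbonyl π* orbital, so C6 shifts suprafacially from C4 to C5 while the alkoxide oxygen becomes the C4 carbonyl; this is the aluminium-alkoxide-promoted α-ketol (acyloin) rearrangement, closest in type to the D-homo annulation of 17-hydroxy-20-oxo steroids and to the interconversion of bicyclo[2.2.2]octane and bicyclo[3.2.1]octane ketols. The five-membered ring (C1, C8, C5, C6, C7) is closed by this 1,2-shift, a contraction of the C1–C7–C6–C4–C5–C8 ring, not by a cyclisation. The new stereocentre C5 is fixed by geometry, since C6 can reach only the face of the C5 carbonyl on its own side, and C6 migrates with retention, so the aryl group syn to C2=C3 becomes endo and the methyl group exo. The selectivity needed is migration of C6 and not of the vinylic C3; both shifts are reversible, and only the C6 shift gives a carbonyl conjugated with the C2=C3 enol ether and removed from the electron-poor position beside the ketal, so equilibration should collect 10. Al(OtBu)3 has no transferable hydride, which excludes Meerwein–Ponndorf–Verley reduction, and the covalent Al–O bond disfavours the cycloreversion open to a free alkoxide.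

Step 8
Reactants: 10 C5-hydroxy bicyclo[3.2.1]oct-2-en-4-one
Product: 11 1-allyl-3,5,8,8-tetramethoxy-7-methyl-6-[3-methoxy-4-(triisopropylsilyloxy)phenyl]bicyclo[3.2.1]oct-2-en-4-one
Conditions: MeOTf (5 equiv), 2,6-di-tert-butyl-4-methylpyridine (6 equiv), CH2Cl2, rt to 40 °C
Reagents that add atoms: methyl trifluoromethanesulfonate, COS(=O)(=O)C(F)(F)F
Why: O-Alkylation of a hindered tertiary alcohol with methyl triflate buffered by a non-nucleophilic pyridine; no alkoxide is generated, so neither the ketol nor the silyl ether is disturbed.

Step 9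
Reactants: 11 C8 dimethyl ketal
Product: 12 1-allyl-3,5-dimethoxy-7-methyl-6-[3-methoxy-4-(triisopropylsilyloxy)phenyl]bicyclo[3.2.1]oct-2-ene-4,8-dione
Conditions: TFA/H2O (9:1), CH2Cl2, 0 °C to rt
Reagents that add atoms: water, O
Why: Acid-catalysed ketal hydrolysis; it precedes the reduction because the C2=C3 enol ether resists protonation only while it is conjugated with the C4 carbonyl, and the aryl triisopropylsilyl ether tolerates aqueous acid.

Step 10
Reactants: 12 bicyclo[3.2.1]oct-2-ene-4,8-dione
Product: 13 (1R,4S,5R,6S,7R)-4-hydroxy-3,5-dimethoxy-7-methyl-1-(prop-2-en-1-yl)-6-[3-methoxy-4-(triisopropylsilyloxy)phenyl]bicyclo[3.2.1]oct-2-en-8-one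
Conditions: NaBH4 (1.0 equiv), CeCl3·7H2O (1.2 equiv), MeOH, −78 °C
Reagents that add atoms: none
Why: Luche 1,2-reduction: the hard borohydride–methanol species should add to the α-methoxy enone carbonyl, where the C3 methoxy oxygen and the C4 carbonyl oxygen can chelate the trivalent cerium ion, in preference to the C8 carbonyl flanked by two fully substituted bridgeheads. Hydride should enter C4 from the face turned towards C8, anti to the endo aryl group on C6, which gives the (4S) alcohol with the hydroxyl on the side of the C6–C7 bridge.

Step 11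
Reactants: 13 silyl-protected target
Product: 14 (1R,4S,5R,6S,7R)-4-hydroxy-6-(4-hydroxy-3-methoxyphenyl)-3,5-dimethoxy-7-methyl-1-(prop-2-en-1-yl)bicyclo[3.2.1]oct-2-en-8-one (CNP0330966.1)
Conditions: TBAF (1.2 equiv), AcOH (1.2 equiv), THF, 0 °C
Reagents that add atoms: none
Why: Fluoride-induced cleavage of the aryl silyl ether; acetic acid buffers the phenoxide so that the β-hydroxy ketone is not exposed to base.

## Compound list

1 | apiole, 4,7-dimethoxy-5-(prop-2-en-1-yl)-1,3-benzodioxole | C=CCc1cc(OC)c2OCOc2c1OC | starting material
2 | 3,6-dimethoxy-4-(prop-2-en-1-yl)benzene-1,2-diol | C=CCc1cc(OC)c(O)c(O)c1OC | intermediate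
3 | 2-hydroxy-3,6-dimethoxy-4-(prop-2-en-1-yl)phenyl acetate | C=CCc1cc(OC)c(OC(C)=O)c(O)c1OC | intermediate
4 | (E)-isoeugenol | C/C=C/c1ccc(O)c(OC)c1 | starting material
5 | triisopropyl{2-methoxy-4-[(1E)-prop-1-en-1-yl]phenoxy}silane | C/C=C/c1ccc(O[Si](C(C)C)(C(C)C)C(C)C)c(OC)c1 | intermediate
6 | 2,5,5-trimethoxy-6-oxo-4-(prop-2-en-1-yl)cyclohexa-1,3-dien-1-yl acetate (masked ortho-quinone) | C=CCC1=CC(OC)=C(OC(C)=O)C(=O)C1(OC)OC | intermediate
7 | racemic bicyclo[2.2.2]octenone bridgehead acetate (both enantiomers written) | C=CC[C@@]12C=C(OC)[C@@](OC(C)=O)(C(=O)C1(OC)OC)[C@H](c1ccc(O[Si](C(C)C)(C(C)C)C(C)C)c(OC)c1)[C@H]2C.C=CC[C@]12C=C(OC)[C@](OC(C)=O)(C(=O)C1(OC)OC)[C@@H](c1ccc(O[Si](C(C)C)(C(C)C)C(C)C)c(OC)c1)[C@@H]2C | intermediate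
8 | enantiopure bicyclo[2.2.2]octenone bridgehead acetate | C=CC[C@@]12C=C(OC)[C@@](OC(C)=O)(C(=O)C1(OC)OC)[C@H](c1ccc(O[Si](C(C)C)(C(C)C)C(C)C)c(OC)c1)[C@H]2C | intermediate
9 | bridgehead-hydroxy bicyclo[2.2.2]oct-2-en-5-one (precursor of the key step) | C=CC[C@@]12C=C(OC)[C@@](O)(C(=O)C1(OC)OC)[C@H](c1ccc(O[Si](C(C)C)(C(C)C)C(C)C)c(OC)c1)[C@H]2C | intermediate
10 | C5-hydroxy bicyclo[3.2.1]oct-2-en-4-one, C8 dimethyl ketal (product of the key step) | C=CC[C@@]12C=C(OC)C(=O)[C@@](O)(C1(OC)OC)[C@H](c1ccc(O[Si](C(C)C)(C(C)C)C(C)C)c(OC)c1)[C@H]2C | intermediate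
11 | C5-methoxy bicyclo[3.2.1]oct-2-en-4-one, C8 dimethyl ketal | C=CC[C@@]12C=C(OC)C(=O)[C@@](OC)(C1(OC)OC)[C@H](c1ccc(O[Si](C(C)C)(C(C)C)C(C)C)c(OC)c1)[C@H]2C | intermediate
12 | O-triisopropylsilyl bicyclo[3.2.1]oct-2-ene-4,8-dione | C=CC[C@@]12C=C(OC)C(=O)[C@@](OC)(C1=O)[C@H](c1ccc(O[Si](C(C)C)(C(C)C)C(C)C)c(OC)c1)[C@H]2C | intermediate
13 | O-triisopropylsilyl ether of the target | C=CC[C@@]12C=C(OC)[C@H](O)[C@@](OC)(C1=O)[C@H](c1ccc(O[Si](C(C)C)(C(C)C)C(C)C)c(OC)c1)[C@H]2C | intermediate
14 | CNP0330966.1 | C=CC[C@@]12C=C(OC)[C@H](O)[C@@](OC)(C1=O)[C@H](c1ccc(O)c(OC)c1)[C@H]2C | target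

## Step count and least certain steps

Total: 11 steps. Longest linear sequence: 10 steps (from 1 through steps 1, 2 and 4–11).

**Step 7 (key step).** The shift may take the vinylic C3 instead of C6, the equilibrium may not favour 10, or the bridgehead alkoxide may drive cycloreversion to diene and styrene.
Fallback: it sets out from silyl ether 5 and comes back at dione 12, bypassing 6–11. Commercial 2,3,4-trimethoxyphenol F1 is O-allylated (allyl bromide, K2CO3, acetone) to allyl 2,3,4-trimethoxyphenyl ether F2. Claisen rearrangement (N,N-diethylaniline, 190 °C) gives 6-allyl-2,3,4-trimethoxyphenol F3. PhI(OAc)2 in methanol gives the para-quinone monoketal 4,4,5,6-tetramethoxy-2-(prop-2-en-1-yl)cyclohexa-2,5-dien-1-one F4. Ionisation of the ketal with TMSOTf at low temperature in the presence of 5 should give, by the known cationic (5+2) cycloaddition of such ketals with propenylarenes and aqueous work-up, the racemic dione F5. Chromatography on a chiral phase gives 12.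

**Step 4.** Methanol may attack the unsubstituted ring carbon para to the phenol during dearomatisation. The crowded, donor-substituted diene may also react too slowly with the 1,2-disubstituted styrene, and endo selectivity may be eroded.
Fallback: it sets out from phenol 3 and comes back at 7, using bromine as a blocking and activating group. NBS in acetonitrile brominates the only free ring position to give 5-bromo-2-hydroxy-3,6-dimethoxy-4-(prop-2-en-1-yl)phenyl acetate F6. Oxidation with PhI(OAc)2 in methanol gives the brominated masked ortho-quinone 3-bromo-2,5,5-trimethoxy-6-oxo-4-(prop-2-en-1-yl)cyclohexa-1,3-dien-1-yl acetate F7, more electron-poor and closed to para attack. Cycloaddition with 5 gives the racemic 2-bromo cycloadduct F8. Bu3SnH with AIBN removes the vinylic bromine to give 7.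

**Step 2.** Regioselection between the two catechol hydroxyls may be poor, so the acetate may end up on the wrong oxygen or as a mixture.
Fallback: it sets out from no intermediate of the route; it replaces 1 and 2 by commercial 2,5-dimethoxyphenol F9 and comes back at 3, so it also covers a failure of step 1. MOMCl and iPr2NEt give 1,4-dimethoxy-2-(methoxymethoxy)benzene F10. Directed ortho-lithiation between the two oxygens (n-BuLi, THF), then B(OMe)3 and H2O2/NaOH, gives 3,6-dimethoxy-2-(methoxymethoxy)phenol F11, an unambiguously monoprotected symmetric catechol. O-Allylation gives 2-(allyloxy)-1,4-dimethoxy-3-(methoxymethoxy)benzene F12. Because both ortho positions are blocked, para-Claisen rearrangement (190 °C) places the allyl group to give 3,6-dimethoxy-2-(methoxymethoxy)-4-(prop-2-en-1-yl)phenol F13. Acetylation gives 3,6-dimethoxy-2-(methoxymethoxy)-4-(prop-2-en-1-yl)phenyl acetate F14, and TFA in CH2Cl2 removes the acetal to give 3.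

**Step 10.** Hydride may add competitively at the strained C8 carbonyl, or attack C4 from the face of the C6–C7 bridge.
Fallback: it sets out from dione 12 and comes back at target 14. Excess NaBH4 with CeCl3·7H2O reduces both carbonyls to the C4,C8-diol F15; the C8 configuration is of no consequence. TESCl and imidazole at low temperature silylate the more accessible allylic C4 hydroxyl to give the C4 triethylsilyl ether F16. Dess–Martin periodinane re-oxidises C8 to give the C4-triethylsilyloxy C8-ketone F17. TBAF buffered with AcOH removes both silyl groups to give 14.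

## Further compounds

F1 | step 7 | 2,3,4-trimethoxyphenol | COc1ccc(O)c(OC)c1OC
F2 | step 7 | allyl 2,3,4-trimethoxyphenyl ether | C=CCOc1ccc(OC)c(OC)c1OC
F3 | step 7 | 6-allyl-2,3,4-trimethoxyphenol | C=CCc1cc(OC)c(OC)c(OC)c1O
F4 | step 7 | 4,4,5,6-tetramethoxy-2-(prop-2-en-1-yl)cyclohexa-2,5-dien-1-one | C=CCC1=CC(OC)(OC)C(OC)=C(OC)C1=O
F5 | step 7 | racemic O-triisopropylsilyl bicyclo[3.2.1]oct-2-ene-4,8-dione (both enantiomers written) | C=CC[C@@]12C=C(OC)C(=O)[C@@](OC)(C1=O)[C@H](c1ccc(O[Si](C(C)C)(C(C)C)C(C)C)c(OC)c1)[C@H]2C.C=CC[C@]12C=C(OC)C(=O)[C@](OC)(C1=O)[C@@H](c1ccc(O[Si](C(C)C)(C(C)C)C(C)C)c(OC)c1)[C@@H]2C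
F6 | step 4 | 5-bromo-2-hydroxy-3,6-dimethoxy-4-(prop-2-en-1-yl)phenyl acetate | C=CCc1c(Br)c(OC)c(OC(C)=O)c(O)c1OC
F7 | step 4 | 3-bromo-2,5,5-trimethoxy-6-oxo-4-(prop-2-en-1-yl)cyclohexa-1,3-dien-1-yl acetate | C=CCC1=C(Br)C(OC)=C(OC(C)=O)C(=O)C1(OC)OC
F8 | step 4 | racemic 2-bromo analogue of cycloadduct 7 (both enantiomers written) | C=CC[C@@]12C(Br)=C(OC)[C@@](OC(C)=O)(C(=O)C1(OC)OC)[C@H](c1ccc(O[Si](C(C)C)(C(C)C)C(C)C)c(OC)c1)[C@H]2C.C=CC[C@]12C(Br)=C(OC)[C@](OC(C)=O)(C(=O)C1(OC)OC)[C@@H](c1ccc(O[Si](C(C)C)(C(C)C)C(C)C)c(OC)c1)[C@@H]2C
F9 | step 2 | 2,5-dimethoxyphenol | COc1ccc(OC)c(O)c1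
F10 | step 2 | 1,4-dimethoxy-2-(methoxymethoxy)benzene | COCOc1cc(OC)ccc1OC
F11 | step 2 | 3,6-dimethoxy-2-(methoxymethoxy)phenol | COCOc1c(O)c(OC)ccc1OC
F12 | step 2 | 2-(allyloxy)-1,4-dimethoxy-3-(methoxymethoxy)benzene | C=CCOc1c(OC)ccc(OC)c1OCOC
F13 | step 2 | 3,6-dimethoxy-2-(methoxymethoxy)-4-(prop-2-en-1-yl)phenol | C=CCc1cc(OC)c(O)c(OCOC)c1OC
F14 | step 2 | 3,6-dimethoxy-2-(methoxymethoxy)-4-(prop-2-en-1-yl)phenyl acetate | C=CCc1cc(OC)c(OC(C)=O)c(OCOC)c1OC
F15 | step 10 | C4,C8-diol of the silyl-protected skeleton (C8 hydroxyl syn to the C6–C7 bridge) | C=CC[C@@]12C=C(OC)[C@H](O)[C@@](OC)([C@@H]1O)[C@H](c1ccc(O[Si](C(C)C)(C(C)C)C(C)C)c(OC)c1)[C@H]2C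
F16 | step 10 | C4 triethylsilyl ether of the diol | C=CC[C@@]12C=C(OC)[C@H](O[Si](CC)(CC)CC)[C@@](OC)([C@@H]1O)[C@H](c1ccc(O[Si](C(C)C)(C(C)C)C(C)C)c(OC)c1)[C@H]2C
F17 | step 10 | C4-triethylsilyloxy C8-ketone | C=CC[C@@]12C=C(OC)[C@H](O[Si](CC)(CC)CC)[C@@](OC)(C1=O)[C@H](c1ccc(O[Si](C(C)C)(C(C)C)C(C)C)c(OC)c1)[C@H]2C
A1 | alternative 1 | bicyclo[3.2.1]octan-8-one with C3 dimethyl ketal, C4 silyl ether and aryl pivalate | C=CC[C@@]12CC(OC)(OC)[C@H](O[Si](C)(C)C(C)(C)C)[C@@](OC)(C1=O)[C@H](c1ccc(OC(=O)C(C)(C)C)c(OC)c1)[C@H]2C
A2 | alternative 1 | C8 trimethylsilyl enol ether of the cyclopentanone carrying the 1-silyloxy-2-methoxyallyl chain on C5 | C=CCC1=C(O[Si](C)(C)C)[C@](OC)([C@@H](O[Si](C)(C)C(C)(C)C)C(OC)=C)[C@H](c2ccc(OC(=O)C(C)(C)C)c(OC)c2)[C@H]1C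
A3 | alternative 2 | C8 triethylsilyl enol ether of 2-allyl-5-methoxy-3-methyl-4-arylcyclopentanone | C=CCC1=C(O[Si](CC)(CC)CC)[C@H](OC)[C@H](c2ccc(O[Si](C)(C)C(C)(C)C)c(OC)c2)[C@H]1C
A4 | alternative 2 | cross-conjugated α-methoxy dienone | C=CC/C(=C\C)C(=O)/C(OC)=C/c1ccc(O[Si](C)(C)C(C)(C)C)c(OC)c1
A5 | alternative 3 | O-tert-butyldimethylsilyl bicyclo[3.2.1]oct-2-ene-4,8-dione | C=CC[C@@]12C=C(OC)C(=O)[C@@](OC)(C1=O)[C@H](c1ccc(O[Si](C)(C)C(C)(C)C)c(OC)c1)[C@H]2C
A6 | alternative 3 | 2-allyl-5-methoxy-5-(methoxyacetyl)-3-methyl-4-arylcyclopentanone | C=CCC1C(=O)[C@](OC)(C(=O)COC)[C@H](c2ccc(O[Si](C)(C)C(C)(C)C)c(OC)c2)[C@H]1C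
A7 | alternative 3 | enaminone from A6 and DMF dimethyl acetal | C=CCC1C(=O)[C@](OC)(C(=O)/C(OC)=C/N(C)C)[C@H](c2ccc(O[Si](C)(C)C(C)(C)C)c(OC)c2)[C@H]1C
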